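All runs were computed for an exercise, and the scatter is random.

The vessel was closed, stirred and isothermal, with starting material in the first phase and reagent in the second.

| flask | starting material | reagent in the second phase | remark | time | volume of the second phase over the first |
|---|---|---|---|---|---|
| autumn | 20 mM | 0.95 equiv | the very flask that is asked about, followed so far |  |  |
| dusk | 40 mM | 0.95 equiv | run made earlier |  |  |
| flask | 20 mM | 0.950 equiv |  | 2.0 min | 0.50 |

- autumn (time / s: target / %, starting material / %): 12.0: 4, 87; 25.0: 4, 79; 40.0: 2, 77; 50.0: 4, 70; 60.0: 3, 68
- dusk (time / s: target / %, starting material / %): 15.0: 0, 88; 30.0: 1, 77; 50.0: 4, 68; 60.0: 4, 65; 80.0: 10, 55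

(scatter of a reading: 2 percentage points)

- in the second phase: reagent in the second phase; everything else is in the first
- charges count per volume of the first phase; a concentration in a rate is the amount of a species over the volume of its own phase; every rate counts per litre of the first phase
- the earlier runs hold the two phases in the same ratio of volumes as the flask asked about
- what has gone from starting material into another species counts as reacted, even if it can come back

- how much target there is at 2.0 min, in percent of the starting material charged
- part of the starting material charged that has reacted at 2.0 min

1. At 60.0 s the autumn flask held 68% of its starting material and the dusk flask, charged at 40 mM, held 65%. That gap of 3 percentage points stood against a scatter of 2 points per reading, so I took the bench rule for first-order decay: find a half-life, count half-lives.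

2. Autumn's first reading, 87% at 12.0 s, gave an early half-life τe = 0.995 min. That made 2.01 half-lives to 2.0 min, so the rule promised 24.8% left.

3. The rule broke inside the autumn run: for 60.0 s it promised 49.8%, but autumn read 68%. Between 25.0 s and 60.0 s, τ = 2.70 min is the late half-life, the time in which starting material halves at the pace of autumn's later readings. The ratio τ/τe = 2.71, read off scattered readings, marked the border: autumn's readings did not follow one time constant.

4. So I counted from autumn's last reading. There remained 0.370 late half-lives, so my estimate was 52.6% left and 47.4% reacted.

5. The forecast gave 14% target and 55% reacted, noting “The rate slows with time”; its reacted share stood above mine.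

6. The flask gave 8.89% target and 44.1% reacted.

    starting material + reagent in the reaction phase → target (k = 0.308 M⁻¹ s⁻¹)
    starting material ⇌ dormant form (K = 0.560, k = 0.00984 s⁻¹)
    reagent in the reaction phase + target → over-reacted product (k = 0.317 M⁻¹ s⁻¹)
    reagent in the reaction phase ⇌ reagent in the second phase, rate k4*([reagent in the reaction phase] - [reagent in the second phase]/K4) per volume of the first phase (partition coefficient = 2.50, kL = 0.0137 s⁻¹)
    2 reagent in the reaction phase → self-condensation product (k = 0.280 M⁻¹ s⁻¹)
    starting material + target → side product (k = 0.210 M⁻¹ s⁻¹)

Dormant form stood at 31.5% at 2.00 min, and its exchange with starting material (an off-path reservoir) has, by that step alone and both ways together, a relaxation half-life of 0.421 min, shorter than 2.0 min. Counted with τ from the flask's 66.5% at 1.00 min, starting material came to 51.4% at 2.00 min; the flask held 55.9%.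

7. For the same flask read at 3.0 min, τ counted from 55.9% gave 56.8% reacted. The computed neighbour gave 49.2% reacted and 11.6% target.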